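**Retrosynthetic overview**

- The piperidine nitrogen N1 is bonded to C2 (carrying the methyl group, neighbour of the C3 carbinol) and to C6 (carrying the chain C1'–C16'). Both N–C bonds are cut back to the C2 and C6 carbonyl groups of an acyclic 3-hydroxy-2,6-dione, and C6–H to a final cis-selective hydrogenation.
- Key disconnection: a transaminase aminates the C2 methyl ketone (C2–N1), and the new amine condenses with the C6 ketone (N1=C6). This closes the only ring of the route, the six-membered ring N1–C2–C3–C4–C5–C6, first as a Δ1-piperideine.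
- The dione is assembled at C6–C1' by a Weinreb ketone synthesis. The C1–C6 amide comes from (S)-5-oxotetrahydrofuran-2-carboxylic acid (source of C3), with the C2 ketone masked as a dioxolane.
- The C1'–C16' Grignard reagent comes from 11-bromoundec-1-ene: opening of (S)-propylene oxide (C15'), ozonolysis and Keck allylation (C4'), hydroboration and bromination (C1').
- O4' and O15' stay benzylated until the last hydrogenation, which reduces the imine and frees both hydroxyls.

Key step: step 14

Numbering: ring atoms N1, C2–C6; chain atoms C1'–C16' counted from the ring; in the open-chain dione C2, C3, C6, C10 and C21 correspond to C2, C3, C6, C4' and C15' of the target.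

Remark on the chemistry: in the open-chain dione O3 (γ to C6) and O10 (δ to C6) can both add to the C6 ketone, and with both free any acid would lock them into a 1,6-dioxaspiro[4.5]decane spiroketal with no C6 carbonyl left; O10 and O21 are therefore carried as benzyl ethers through the key step and only O3 is free there.

**Route**

Step 1
Reactants: 1 11-bromoundec-1-ene; 2 (S)-propylene oxide
Product: 4 (S)-tetradec-13-en-2-ol, via undec-10-en-1-ylmagnesium bromide 3 (not isolated)
Conditions: Mg, THF, 40 °C; then CuI (10 mol%), 2, THF, −30 → 0 °C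
Reagents that add atoms: none
Why: Copper-catalysed Grignard opening of a monosubstituted epoxide is an SN2 attack at the CH2 terminus, so the C–O stereocentre of 2 is not touched and becomes the (S)-carbinol C15' of the chain.

Step 2
Reactants: 4 (S)-tetradec-13-en-2-ol
Product: 5 (S)-13-(benzyloxy)tetradec-1-ene
Conditions: NaH, BnBr, Bu4NI (cat.), THF/DMF, 0 °C → rt
Reagents that add atoms: benzyl bromide, BrCc1ccccc1
Why: Williamson etherification of the sodium alkoxide with benzyl bromide leaves the stereocentre untouched, and the benzyl ether is stable to every later step up to the final hydrogenolysis.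

Step 3
Reactants: 5 (S)-13-(benzyloxy)tetradec-1-ene
Product: 7 (S)-12-(benzyloxy)tridecanal, via secondary ozonide 6 (not isolated)
Conditions: O3, CH2Cl2, −78 °C (stopped at first blue colour); then PPh3, −78 °C → rt
Reagents that add atoms: ozone, [O-][O+]=O
Why: Ozonolysis with reductive phosphine work-up cleaves the terminal alkene to the aldehyde one carbon shorter, and the alkene consumes ozone far faster than the benzyl ether does.

Step 4
Reactants: 7 (S)-12-(benzyloxy)tridecanal
Product: 8 (4S,15S)-15-(benzyloxy)hexadec-1-en-4-ol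
Conditions: (R)-BINOL (20 mol%), Ti(OiPr)4 (10 mol%), 4 Å MS, CH2Cl2; allylSnBu3, −20 °C, 72 h; aq. NaHCO3
Reagents that add atoms: allyltributylstannane, C=CC[Sn](CCCC)(CCCC)CCCC
Why: Keck asymmetric allylation, in which the (R)-BINOL–titanium Lewis acid exposes the Re face of the unbranched aldehyde to the allylstannane and so sets the new carbinol C4' as (S) under catalyst control, independent of the remote C15' centre.

Step 5
Reactants: 8 (4S,15S)-15-(benzyloxy)hexadec-1-en-4-ol
Product: 9 (4S,15S)-4,15-bis(benzyloxy)hexadec-1-ene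
Conditions: NaH, BnBr, Bu4NI (cat.), THF/DMF, 0 °C → rt
Reagents that add atoms: benzyl bromide, BrCc1ccccc1
Why: Williamson etherification caps O4', the oxygen that would otherwise take part in spiroketal formation at C6 later on.

Step 6
Reactants: 9 (4S,15S)-4,15-bis(benzyloxy)hexadec-1-ene
Product: 11 (4S,15S)-4,15-bis(benzyloxy)hexadecan-1-ol, via B-alkyl-9-BBN adduct 10 (not isolated)
Conditions: 9-BBN, THF, 0 °C → rt; then NaOH, H2O2, 0 °C → rt
Reagents that add atoms: hydrogen peroxide, OO
Why: Hydroboration–oxidation, in which 9-BBN places boron on the terminal carbon only (anti-Markovnikov) and alkaline peroxide replaces boron by hydroxyl to give the primary alcohol at C1'.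

Step 7
Reactants: 11 (4S,15S)-4,15-bis(benzyloxy)hexadecan-1-ol
Product: 12 (4S,15S)-4,15-bis(benzyloxy)-1-bromohexadecane
Conditions: CBr4, PPh3, CH2Cl2, 0 °C
Reagents that add atoms: carbon tetrabromide, BrC(Br)(Br)Br
Why: Appel reaction, in which bromide displaces the alkoxyphosphonium group at the primary carbon under neutral conditions that leave the benzyl ethers alone.

Step 8
Reactants: 13 (S)-5-oxotetrahydrofuran-2-carboxylic acid
Product: 15 (S)-5-acetyldihydrofuran-2(3H)-one, via acid chloride 14 (not isolated)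
Conditions: (COCl)2, DMF (cat.), CH2Cl2, 0 °C → rt, evaporate; MeZnCl, Pd(PPh3)4 (3 mol%), THF, 0 °C → rt
Reagents that add atoms: methylzinc chloride, C[Zn]Cl
Why: Acid chloride formation followed by Negishi acylation (oxidative addition of the acyl chloride to zerovalent palladium, transmetalation from zinc, reductive elimination) gives the methyl ketone, and the non-basic zinc reagent neither opens the lactone nor enolises the α-stereocentre, the future C3.

Step 9
Reactants: 15 (S)-5-acetyldihydrofuran-2(3H)-one
Product: 16 (S)-5-(2-methyl-1,3-dioxolan-2-yl)dihydrofuran-2(3H)-one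
Conditions: TMSOCH2CH2OTMS, TMSOTf (5 mol%), CH2Cl2, −78 → −20 °C; pyridine quench
Reagents that add atoms: 1,2-bis(trimethylsilyloxy)ethane, C[Si](C)(C)OCCO[Si](C)(C)C
Why: Noyori ketalisation protects the ketone at low temperature without the protic acid and heat that could enolise the adjacent stereocentre.

Step 10
Reactants: 16 (S)-5-(2-methyl-1,3-dioxolan-2-yl)dihydrofuran-2(3H)-one
Product: 17 (S)-4-hydroxy-N-methoxy-N-methyl-4-(2-methyl-1,3-dioxolan-2-yl)butanamide
Conditions: MeNHOMe·HCl, iPrMgCl, THF, −20 → 0 °C; crude product used at once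
Reagents that add atoms: N,O-dimethylhydroxylamine hydrochloride, CNOC.Cl
Why: Aminolysis of the lactone by the chloromagnesium amide of N,O-dimethylhydroxylamine (Weinreb amide formation) opens the ring at the acyl carbon and leaves the C–O stereocentre untouched.

Step 11
Reactants: 17 (S)-4-hydroxy-N-methoxy-N-methyl-4-(2-methyl-1,3-dioxolan-2-yl)butanamide
Product: 18 (S)-N-methoxy-N-methyl-4-(2-methyl-1,3-dioxolan-2-yl)-4-[(triethylsilyl)oxy]butanamide
Conditions: Et3SiCl, imidazole, DMF, 0 °C → rt
Reagents that add atoms: chlorotriethylsilane, CC[Si](Cl)(CC)CC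
Why: Imidazole-assisted silylation of the secondary alcohol stops relactonisation and protects O3 through the Grignard step with a group that mild acid removes later.

Step 12
Reactants: 12 (4S,15S)-4,15-bis(benzyloxy)-1-bromohexadecane; 18 (S)-N-methoxy-N-methyl-4-(2-methyl-1,3-dioxolan-2-yl)-4-[(triethylsilyl)oxy]butanamide
Product: 20 (1S,8S,19S)-8,19-bis(benzyloxy)-1-(2-methyl-1,3-dioxolan-2-yl)-1-[(triethylsilyl)oxy]icosan-4-one, via Grignard reagent 19 (not isolated)
Conditions: Mg, THF, 45 °C; then 18, THF, −10 → 0 °C; aqueous work-up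
Reagents that add atoms: none
Why: Weinreb ketone synthesis, in which the Grignard reagent adds once and the magnesium-chelated tetrahedral intermediate holds until work-up, so the C6 ketone forms without over-addition while the dioxolane shields C2.

Step 13
Reactants: 20 (1S,8S,19S)-8,19-bis(benzyloxy)-1-(2-methyl-1,3-dioxolan-2-yl)-1-[(triethylsilyl)oxy]icosan-4-one
Product: 21 (3S,10S,21S)-10,21-bis(benzyloxy)-3-hydroxydocosane-2,6-dione
Conditions: 1 M aq. HCl/THF (1:3), rt, stopped as soon as the ketal is consumed
Reagents that add atoms: water, O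
Why: Acid-catalysed hydrolysis removes the labile triethylsilyl ether and the dioxolane in one operation while the benzyl ethers stay, and with O10 blocked the freed O3 can only form a reversible five-membered hemiketal with C6.

Step 14
Reactants: 21 (3S,10S,21S)-10,21-bis(benzyloxy)-3-hydroxydocosane-2,6-dione
Product: 23 (2R,3S)-6-[(4S,15S)-4,15-bis(benzyloxy)hexadecyl]-2-methyl-2,3,4,5-tetrahydropyridin-3-ol, via amino ketone 22 (not isolated)
Conditions: amine transaminase (chosen by screening to give the 2R amine), pyridoxal 5'-phosphate (1 mM), iPrNH2 (0.5 M), phosphate buffer pH 8.0, DMSO (20% v/v), substrate 5–10 mM, 30 °C; then pH 11, MTBE extraction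
Reagents that add atoms: isopropylamine, CC(C)N
Why: The pyridoxamine form of the enzyme condenses with the C2 carbonyl to a ketimine, the active-site lysine shifts a proton from the cofactor's benzylic carbon to C2 through a quinonoid, and transimination releases the (2R)-amine 22 while isopropylamine recharges the cofactor and leaves as acetone. The closest known reaction type is the ω-transaminase monoamination of 2,6-diketones at the methyl ketone with spontaneous closure to 2,6-disubstituted Δ1-piperideines, together with the amination of α-hydroxy methyl ketones by the same enzyme class. The ring N1–C2–C3–C4–C5–C6 closes by 6-exo-trig attack of the new amine on the C6 carbonyl and loss of water to the endocyclic N1=C6 imine, which takes the amine out of the transamination equilibrium. C2 is the only new stereocentre and is set by the enzyme: the pocket seats the methyl group in its small site and the C3 side in its large site and protonates one face only, whatever the configuration at C3. The step needs regioselectivity for C2 over C6 and retention at C3; C6 is flanked by two methylene chains that do not fit the small site, and the C3–H is not expected to enolise at pH 8 and 30 °C. With O10 and O21 benzylated only O3 can reach C6, and its hemiketal opens reversibly, so the C6 carbonyl stays available for the imine.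

Step 15
Reactants: 23 (2R,3S)-6-[(4S,15S)-4,15-bis(benzyloxy)hexadecyl]-2-methyl-2,3,4,5-tetrahydropyridin-3-ol
Product: 25 (2R,3S,6S)-6-[(4S,15S)-4,15-dihydroxyhexadecyl]-2-methylpiperidin-3-ol, via piperidine bis(benzyl ether) 24 (not isolated)
Conditions: H2 (4 bar), Pd(OH)2/C, MeOH/AcOH (10:1), rt; aq. NH3 work-up
Reagents that add atoms: none
Why: Heterogeneous hydrogenation followed by hydrogenolysis, in which hydrogen is delivered to C6 of the adsorbed cyclic imine on the face opposite the C2 methyl group so that the chain ends cis to the methyl with all three ring substituents equatorial (6S), after which the same catalyst cleaves both benzyl ethers in the acidic medium.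

**Compound list**

1 | 11-bromoundec-1-ene | C=CCCCCCCCCCBr | starting material
2 | (S)-propylene oxide | C[C@H]1CO1 | starting material
3 | undec-10-en-1-ylmagnesium bromide | C=CCCCCCCCCC[Mg]Br | intermediate
4 | (S)-tetradec-13-en-2-ol | C[C@H](O)CCCCCCCCCCC=C | intermediate
5 | (S)-13-(benzyloxy)tetradec-1-ene | C[C@H](OCc1ccccc1)CCCCCCCCCCC=C | intermediate
6 | 3-[(11S)-11-(benzyloxy)dodecyl]-1,2,4-trioxolane (secondary ozonide, both epimers at the ring carbon) | C[C@H](OCc1ccccc1)CCCCCCCCCCC2OCOO2 | intermediate
7 | (S)-12-(benzyloxy)tridecanal | C[C@H](OCc1ccccc1)CCCCCCCCCCC=O | intermediate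
8 | (4S,15S)-15-(benzyloxy)hexadec-1-en-4-ol | C[C@H](OCc1ccccc1)CCCCCCCCCC[C@H](O)CC=C | intermediate
9 | (4S,15S)-4,15-bis(benzyloxy)hexadec-1-ene | C[C@H](OCc1ccccc1)CCCCCCCCCC[C@H](OCc1ccccc1)CC=C | intermediate
10 | 9-[(4R,15S)-4,15-bis(benzyloxy)hexadecyl]-9-borabicyclo[3.3.1]nonane (same spatial arrangement as 9; the C4 descriptor changes only because boron ranks below carbon) | C[C@H](OCc1ccccc1)CCCCCCCCCC[C@H](OCc1ccccc1)CCCB1C2CCCC1CCC2 | intermediate
11 | (4S,15S)-4,15-bis(benzyloxy)hexadecan-1-ol | C[C@H](OCc1ccccc1)CCCCCCCCCC[C@H](OCc1ccccc1)CCCO | intermediate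
12 | (4S,15S)-4,15-bis(benzyloxy)-1-bromohexadecane | C[C@H](OCc1ccccc1)CCCCCCCCCC[C@H](OCc1ccccc1)CCCBr | intermediate
13 | (S)-5-oxotetrahydrofuran-2-carboxylic acid | OC(=O)[C@@H]1CCC(=O)O1 | starting material
14 | (S)-5-oxotetrahydrofuran-2-carbonyl chloride | ClC(=O)[C@@H]1CCC(=O)O1 | intermediate
15 | (S)-5-acetyldihydrofuran-2(3H)-one | CC(=O)[C@@H]1CCC(=O)O1 | intermediate
16 | (S)-5-(2-methyl-1,3-dioxolan-2-yl)dihydrofuran-2(3H)-one | CC1(OCCO1)[C@@H]2CCC(=O)O2 | intermediate
17 | (S)-4-hydroxy-N-methoxy-N-methyl-4-(2-methyl-1,3-dioxolan-2-yl)butanamide | CON(C)C(=O)CC[C@H](O)C1(C)OCCO1 | intermediate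
18 | (S)-N-methoxy-N-methyl-4-(2-methyl-1,3-dioxolan-2-yl)-4-[(triethylsilyl)oxy]butanamide | CON(C)C(=O)CC[C@H](O[Si](CC)(CC)CC)C1(C)OCCO1 | intermediate
19 | [(4S,15S)-4,15-bis(benzyloxy)hexadecyl]magnesium bromide | C[C@H](OCc1ccccc1)CCCCCCCCCC[C@H](OCc1ccccc1)CCC[Mg]Br | intermediate
20 | (1S,8S,19S)-8,19-bis(benzyloxy)-1-(2-methyl-1,3-dioxolan-2-yl)-1-[(triethylsilyl)oxy]icosan-4-one | C[C@H](OCc1ccccc1)CCCCCCCCCC[C@H](OCc1ccccc1)CCCC(=O)CC[C@H](O[Si](CC)(CC)CC)C1(C)OCCO1 | intermediate
21 | (3S,10S,21S)-10,21-bis(benzyloxy)-3-hydroxydocosane-2,6-dione | C[C@H](OCc1ccccc1)CCCCCCCCCC[C@H](OCc1ccccc1)CCCC(=O)CC[C@H](O)C(C)=O | intermediate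
22 | (2R,3S,10S,21S)-2-amino-10,21-bis(benzyloxy)-3-hydroxydocosan-6-one | C[C@H](OCc1ccccc1)CCCCCCCCCC[C@H](OCc1ccccc1)CCCC(=O)CC[C@H](O)[C@@H](C)N | intermediate
23 | (2R,3S)-6-[(4S,15S)-4,15-bis(benzyloxy)hexadecyl]-2-methyl-2,3,4,5-tetrahydropyridin-3-ol | C[C@H](OCc1ccccc1)CCCCCCCCCC[C@H](OCc1ccccc1)CCCC1=N[C@H](C)[C@@H](O)CC1 | intermediate
24 | (2R,3S,6S)-6-[(4S,15S)-4,15-bis(benzyloxy)hexadecyl]-2-methylpiperidin-3-ol | C[C@H](OCc1ccccc1)CCCCCCCCCC[C@H](OCc1ccccc1)CCC[C@H]1CC[C@H](O)[C@@H](C)N1 | intermediate
25 | (2R,3S,6S)-6-[(4S,15S)-4,15-dihydroxyhexadecyl]-2-methylpiperidin-3-ol | C[C@H](O)CCCCCCCCCC[C@H](O)CCC[C@H]1CC[C@H](O)[C@@H](C)N1 | target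

**Step count**

Total step count: 15 (steps 1–7 chain, steps 8–11 ring fragment, steps 12–15 union and endgame).
Longest linear sequence: 11 steps (steps 1–7, then 12–15).

**Steps most likely to fail**

1. Step 14 (key step). The lipophilic C22 bis(benzyl ether) may stay out of reach of the enzyme in the aqueous phase, so that turnover stalls, or slow background chemistry of the α-ketol with the amine donor may overtake the enzymatic amination. The fallback builds the C2–N bond chemically before the chain is attached; it sets out from 15 and returns to the route at 23.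
   - Reduction of 15 with LiBH(s-Bu)3 in THF at −78 °C should give, by Felkin–Anh addition anti to the ring oxygen, the threo alcohol (S)-5-[(S)-1-hydroxyethyl]dihydrofuran-2(3H)-one F1.
   - Mitsunobu azidation (PPh3, DIAD, diphenylphosphoryl azide) inverts this carbinol to (S)-5-[(R)-1-azidoethyl]dihydrofuran-2(3H)-one F2.
   - Hydrogenation (H2, Pd/C, MeOH) gives (S)-5-[(R)-1-aminoethyl]dihydrofuran-2(3H)-one F3, whose amine takes the lactone acyl group from O to N to give (5S,6R)-5-hydroxy-6-methylpiperidin-2-one F4.
   - Et3SiCl/imidazole gives (5S,6R)-6-methyl-5-[(triethylsilyl)oxy]piperidin-2-one F5, and Boc2O/DMAP gives tert-butyl (2R,3S)-2-methyl-6-oxo-3-[(triethylsilyl)oxy]piperidine-1-carboxylate F6.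
   - Grignard reagent 19 opens the activated lactam at −78 °C to tert-butyl N-[(2R,3S,10S,21S)-10,21-bis(benzyloxy)-6-oxo-3-[(triethylsilyl)oxy]docosan-2-yl]carbamate F7.
   - CF3CO2H in CH2Cl2 followed by aqueous NaHCO3 removes the Boc and silyl groups, and the freed amino ketone 22 closes to 23.

2. Step 13. Hydrolysis of the dioxolane, which is deactivated by the neighbouring oxygen, may be slow enough that the freed α-ketol sits in acid. It could then shift its carbonyl or epimerise at C3, lose water from the O3–C6 hemiketal, or undergo aldol closure of the 2,6-dione. The fallback separates the two unveilings so that O3 is freed last under near-neutral conditions; it sets out from 17 and returns at 21.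
   - i-Pr3SiOTf/2,6-lutidine gives (S)-N-methoxy-N-methyl-4-(2-methyl-1,3-dioxolan-2-yl)-4-[(triisopropylsilyl)oxy]butanamide F8.
   - Grignard reagent 19 gives (1S,8S,19S)-8,19-bis(benzyloxy)-1-(2-methyl-1,3-dioxolan-2-yl)-1-[(triisopropylsilyl)oxy]icosan-4-one F9.
   - 1 M HCl/THF removes only the dioxolane to give (3S,10S,21S)-10,21-bis(benzyloxy)-3-[(triisopropylsilyl)oxy]docosane-2,6-dione F10. With O3 still silylated, neither the ketol shift nor the hemiketal dehydration can start.
   - HF·pyridine in THF/pyridine then frees O3 and gives 21.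

3. Step 4. Facial selectivity of the allylation may fall short, and the resulting C4' epimer, remote from every other stereocentre, would not be separable later. The fallback takes the C4' configuration from a resolved epoxide; it sets out from 5 and returns at 8.
   - mCPBA in CH2Cl2 gives 2-[(11S)-11-(benzyloxy)dodecyl]oxirane F11 as both epimers at the oxirane carbon.
   - Hydrolytic kinetic resolution with (S,S)-(salen)Co(OAc) (trivalent cobalt) and 0.55 equiv. of water should consume the unwanted epimer as its diol and leave (2S)-2-[(11S)-11-(benzyloxy)dodecyl]oxirane F12.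
   - Vinylmagnesium bromide with CuI (cat.) opens F12 at the terminal carbon and gives 8.

**Further compounds**

F1 | step 14 | (S)-5-[(S)-1-hydroxyethyl]dihydrofuran-2(3H)-one | C[C@H](O)[C@@H]1CCC(=O)O1
F2 | step 14 | (S)-5-[(R)-1-azidoethyl]dihydrofuran-2(3H)-one | C[C@@H](N=[N+]=[N-])[C@@H]1CCC(=O)O1
F3 | step 14 | (S)-5-[(R)-1-aminoethyl]dihydrofuran-2(3H)-one | C[C@@H](N)[C@@H]1CCC(=O)O1
F4 | step 14 | (5S,6R)-5-hydroxy-6-methylpiperidin-2-one | O=C1CC[C@H](O)[C@@H](C)N1
F5 | step 14 | (5S,6R)-6-methyl-5-[(triethylsilyl)oxy]piperidin-2-one | O=C1CC[C@H](O[Si](CC)(CC)CC)[C@@H](C)N1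
F6 | step 14 | tert-butyl (2R,3S)-2-methyl-6-oxo-3-[(triethylsilyl)oxy]piperidine-1-carboxylate | O=C1CC[C@H](O[Si](CC)(CC)CC)[C@@H](C)N1C(=O)OC(C)(C)C
F7 | step 14 | tert-butyl N-[(2R,3S,10S,21S)-10,21-bis(benzyloxy)-6-oxo-3-[(triethylsilyl)oxy]docosan-2-yl]carbamate | C[C@H](OCc1ccccc1)CCCCCCCCCC[C@H](OCc1ccccc1)CCCC(=O)CC[C@H](O[Si](CC)(CC)CC)[C@@H](C)NC(=O)OC(C)(C)C
F8 | step 13 | (S)-N-methoxy-N-methyl-4-(2-methyl-1,3-dioxolan-2-yl)-4-[(triisopropylsilyl)oxy]butanamide | CON(C)C(=O)CC[C@H](O[Si](C(C)C)(C(C)C)C(C)C)C1(C)OCCO1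
F9 | step 13 | (1S,8S,19S)-8,19-bis(benzyloxy)-1-(2-methyl-1,3-dioxolan-2-yl)-1-[(triisopropylsilyl)oxy]icosan-4-one | C[C@H](OCc1ccccc1)CCCCCCCCCC[C@H](OCc1ccccc1)CCCC(=O)CC[C@H](O[Si](C(C)C)(C(C)C)C(C)C)C1(C)OCCO1
F10 | step 13 | (3S,10S,21S)-10,21-bis(benzyloxy)-3-[(triisopropylsilyl)oxy]docosane-2,6-dione | C[C@H](OCc1ccccc1)CCCCCCCCCC[C@H](OCc1ccccc1)CCCC(=O)CC[C@H](O[Si](C(C)C)(C(C)C)C(C)C)C(C)=O
F11 | step 4 | 2-[(11S)-11-(benzyloxy)dodecyl]oxirane (both epimers at the oxirane carbon) | C[C@H](OCc1ccccc1)CCCCCCCCCCC1CO1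
F12 | step 4 | (2S)-2-[(11S)-11-(benzyloxy)dodecyl]oxirane | C[C@H](OCc1ccccc1)CCCCCCCCCC[C@H]1CO1
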